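## The problem

6,8-Diprenylnaringenin (12) is a flavanone. A chroman-4-one (ring C) is fused to a fully substituted phloroglucinol ring A that carries hydroxyls at C5 and C7 and 3-methylbut-2-enyl groups at C6 and C8, and C2 bears a 4-hydroxyphenyl ring B. C2 (S) is the only stereocentre, so no resident centre can direct it and it must come from a catalyst. It is also fragile: C2 is benzylic, bonded to O1 and β to the C4 ketone, so base opens ring C by retro-oxa-Michael reaction. A free 4'-phenoxide can in addition push O1 off C2 through a quinone methide, and either path erodes the configuration. The prenyl groups lie ortho to phenols; strong acid cyclises them to dimethylchromans and hydrogenation reduces them, which excludes hydrogenolysis and hard Lewis acids at the end. Ring A is hexasubstituted, but it is the ring of 2,4,6-trihydroxyacetophenone with its two free carbons prenylated, and the acetyl group already supplies C4 and C3. The feature that opens the key step is that C3, α to the C4 carbonyl, reaches the O-benzylic carbon C2 through C4, C4a, C8a and O1, a six-membered array. Before ring C exists, O1 and the oxygen on C5 are the two equivalent ortho oxygens of one acylphloroglucinol, so a carbenoid at C3 flanked by two identical 4-oxybenzyl ethers gives the same flavanone whichever ether it attacks.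

## Retrosynthesis

**12 from 11.** The last cut removes two O–Si bonds, at O7 and O4'. Silyl ethers are chosen because fluoride buffered with acetic acid frees them without making the 4'-hydroxyl a phenoxide and without acid strong enough to touch the prenyl groups. Methyl or benzyl ethers would need boron tribromide or hydrogen. Precursor 11 already has the chelated 5-hydroxyl free, so the final step only has to unmask phenols.

**11 from 10.** The O5–CH2 bond of the spare 4-silyloxybenzyl ether is cut next. This ether is the unused twin of the group that became ring B. It sits peri to the C4 carbonyl, so magnesium bromide can chelate O5 and the carbonyl oxygen and deliver bromide to the benzylic carbon while the silyl ethers stay. The neighbouring option is to desilylate first and let the unmasked 4-hydroxybenzyl ether leave by 1,6-elimination. That needs a phenoxide para to a benzylic C–O bond, and the same arrangement exists at C4'/C2–O1, so the condition that frees O5 could also open ring C. The ether is therefore removed while O4' is still silylated, and the elimination variant is held in reserve.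

**10 from 9.** The strategic cut is C2–C3. Cutting O1–C2 would mean a reversible oxa-Michael closure that is hard to steer. Cutting C2–aryl would mean conjugate arylation of an unsaturated ring C ketone, which is workable but needs a separately built heterocycle. The C2–C3 cut leads to diazoketone 9, which is achiral, has no ring C and has a twofold axis. Both ring B and the stereocentre then arrive in one neutral step whose only by-product is dinitrogen. The forward reaction must prefer C–H insertion over attack at the ether oxygen and must distinguish the two enantiotopic benzylic hydrogens.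

**9 from 7.** The diazo group is placed on the methyl ketone of 7 by detrifluoroacetylative diazo transfer through the activated diketone 8. The acid chloride/diazomethane alternative would need a benzoic acid that the acetophenone series does not offer. This cut removes only the energetic functional group and leaves a stable ketone.

**7 from 4 and 6.** Two aryl O–CH2 bonds are cut, giving the 2,6-dihydroxy ketone 4 and two equivalents of benzylic alcohol 6. Mitsunobu etherification is preferred to carbonate-mediated alkylation because it is neutral and keeps the aryl silyl ether at O4, which is para to the acyl group and base-labile. Alcohol 6 comes from aldehyde 5 by hydride reduction.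

**4 from 3, and 3 from 1 and 2.** The O4–Si bond is cut first. O4 is the only phenol of 3 that is not chelated to the carbonyl and it is the most acidic, so one equivalent of silyl chloride should select it. The two aryl–CH2 bonds then lead to 2,4,6-trihydroxyacetophenone 1 and prenyl bromide 2. The acetyl group blocks one ring carbon, so only C3 and C5 are open to C-alkylation.

## Roads not taken

Alternative 1: Here ring A itself is disconnected at three carbon–carbon bonds. Heating cyclobutenone A1 with siloxyalkyne A2 would trigger a four-electron ring opening, a [2+2] capture of the alkyne, a second ring opening and a six-electron closure, giving phenol A3. Its merit is regiocontrol: each prenyl group arrives on a defined carbon and the three oxygens come out differentiated, whereas step 1 of the chosen route is a statistical C-alkylation of modest efficiency. Its weak points are that it builds the one part of the target that is commercially available, that A1 and A2 each need several steps, and that the thermolysis exposes two prenyl groups to a ketene-rich medium. After A3 the acyl carbon, ring C and the stereocentre are all still missing. The chosen plan sets against the better prenyl placement that its statistical step is a single operation on cheap material, and that the route spends its effort on the stereocentre.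

Alternative 2: This road cuts C8–C8a and C4a–C5 and grows ring A last. Diene A4 would add to the bromo-enone A5 by conjugate addition and ester condensation, and loss of HBr and methanol would aromatise to A6. The plan is convergent, both prenyl groups are regiodefined, no spectator group has to be removed, and A6 is one desilylation from 12. In step count it is at least the equal of the chosen route, and the stereocentre would come from an established asymmetric hetero-Diels–Alder reaction of aldehyde 5. The weak points lie in the annulation. The nucleophilic terminus of A4 is substituted and hindered. Such cyclisations normally need TiCl4 or a similar strong Lewis acid, which threatens the prenyl alkenes and can ionise the benzylic C2–O1 bond of A5 next to an electron-rich aryl group. The required sequence on a brominated dihydropyranone is also less secured than the individual steps suggest. The stereocentre would thus be made early and then carried through the harshest step. The chosen plan sets against this a ring closure of a known class, run under neutral conditions and placed late.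

Alternative 3: This road cuts C3–C4 and O1–C2. Salicylaldehyde A7 and trimethyl orthoformate A8 would give, under a chiral Brønsted acid, the methoxy ortho-quinone methide A10, which adds styrene A9 in a [4+2] sense to give flavan A11. It forms two bonds and ring C in one step, takes ring B from a simple styrene and avoids diazo chemistry, and in bonds formed per step it is better than the chosen insertion. For this target the cost is high. A11 is at the flavan oxidation level, and its C4 methoxy group must be hydrolysed and oxidised to the ketone in the presence of two prenyl groups and an acid-sensitive 2-aryl chroman, which erases a stereocentre just made. A7 requires one of three phenols of a diprenylated aldehyde to be left free while two are silylated. The free phenol next to a prenyl group and the electron-rich styrene A9 are both exposed to acid. The chosen plan delivers the C4 ketone directly and needs no redox correction.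

Key step: step 6

Remark on materials: aldehyde 5 is taken as a purchasable aryl silyl ether.

Remark on stereochemistry: the sense of induction of Rh2(PTTL)4 on this substrate cannot be predicted with confidence. The ligand enantiomer that gives the 2S series would be chosen from the result of the first run.

## Route

Step 1
Reactants: 1 2,4,6-trihydroxyacetophenone; 2 prenyl bromide (1-bromo-3-methylbut-2-ene)
Product: 3 1-[2,4,6-trihydroxy-3,5-bis(3-methylbut-2-en-1-yl)phenyl]ethanone
Conditions: 2 (2.2 equiv), 10% aq KOH, 0 °C to rt
Reagents that add atoms: none
Why: C-alkylation of the phloroglucinol polyanion (Friedel–Crafts-type allylation): in water the oxygen sites are solvated and the only free ring carbons, C3 and C5, take the allylic bromide. Mono-, gem-di- and O-alkylated by-products are expected and are removed by chromatography, which is acceptable for a first step on inexpensive materials.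

Step 2
Reactants: 3 1-[2,4,6-trihydroxy-3,5-bis(3-methylbut-2-en-1-yl)phenyl]ethanone
Product: 4 1-[4-(tert-butyldimethylsilyloxy)-2,6-dihydroxy-3,5-bis(3-methylbut-2-en-1-yl)phenyl]ethanone
Conditions: TBSCl (1.05 equiv), imidazole, DMF, 0 °C
Reagents that add atoms: tert-butyldimethylsilyl chloride, CC(C)(C)[Si](C)(C)Cl
Why: Regioselective silylation of a phenol: the 4-hydroxyl is the most acidic and the only one not hydrogen-bonded to the acetyl carbonyl, and the 2- and 6-hydroxyls are chelated and flanked by acetyl and prenyl groups, so one equivalent of silyl chloride should go to O4.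

Step 3
Reactants: 5 4-(tert-butyldimethylsilyloxy)benzaldehyde
Product: 6 [4-(tert-butyldimethylsilyloxy)phenyl]methanol
Conditions: NaBH4, MeOH, 0 °C
Reagents that add atoms: none
Why: Hydride reduction of an aryl aldehyde to the benzylic alcohol; the aryl silyl ether tolerates NaBH4 at 0 °C over a short reaction time.

Step 4
Reactants: 4 1-[4-(tert-butyldimethylsilyloxy)-2,6-dihydroxy-3,5-bis(3-methylbut-2-en-1-yl)phenyl]ethanone; 6 [4-(tert-butyldimethylsilyloxy)phenyl]methanol (2.5 equiv)
Product: 7 1-{2,6-bis[4-(tert-butyldimethylsilyloxy)benzyloxy]-4-(tert-butyldimethylsilyloxy)-3,5-bis(3-methylbut-2-en-1-yl)phenyl}ethanone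
Conditions: PPh3, DIAD, THF, 0 °C to rt
Reagents that add atoms: none
Why: Double Mitsunobu etherification: the chelated ortho phenols are acidic enough to protonate the betaine, and each phenoxide displaces the primary benzylic alkoxyphosphonium ion by SN2. The neutral medium should leave the three aryl silyl ethers and the prenyl groups untouched, and the fully substituted ring offers no site for C-alkylation.

Step 5
Reactants: 7 1-{2,6-bis[4-(tert-butyldimethylsilyloxy)benzyloxy]-4-(tert-butyldimethylsilyloxy)-3,5-bis(3-methylbut-2-en-1-yl)phenyl}ethanone
Product: 9 1-{2,6-bis[4-(tert-butyldimethylsilyloxy)benzyloxy]-4-(tert-butyldimethylsilyloxy)-3,5-bis(3-methylbut-2-en-1-yl)phenyl}-2-diazoethanone, via trifluoroacetyl diketone 8 (not isolated)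
Conditions: LiN(SiMe3)2, THF, −78 °C; CF3CO2CH2CF3; aq HCl work-up; then 4-acetamidobenzenesulfonyl azide, Et3N, H2O (1 equiv), MeCN, rt
Reagents that add atoms: 4-acetamidobenzenesulfonyl azide, CC(=O)Nc1ccc(cc1)S(=O)(=O)N=[N+]=[N-] (the two diazo nitrogens); 2,2,2-trifluoroethyl trifluoroacetate, O=C(OCC(F)(F)F)C(F)(F)F (the trifluoroacetyl group of 8, lost again)
Why: Detrifluoroacetylative diazo transfer: the kinetic lithium enolate of the methyl ketone is C-trifluoroacetylated to diketone 8, which takes the diazo group from the sulfonyl azide under Et3N, and the adduct fragments with loss of the trifluoroacetyl group as an N-acylsulfonamide. The method is established for aryl methyl ketones and needs only the methyl group, which the two ortho ethers do not block.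

Step 6
Reactants: 9 1-{2,6-bis[4-(tert-butyldimethylsilyloxy)benzyloxy]-4-(tert-butyldimethylsilyloxy)-3,5-bis(3-methylbut-2-en-1-yl)phenyl}-2-diazoethanone
Product: 10 (2S)-5-[4-(tert-butyldimethylsilyloxy)benzyloxy]-7-(tert-butyldimethylsilyloxy)-2-[4-(tert-butyldimethylsilyloxy)phenyl]-6,8-bis(3-methylbut-2-en-1-yl)chroman-4-one
Conditions: Rh2(PTTL)4 (dirhodium tetrakis[N-phthaloyl-tert-leucinate], 2 mol%, the enantiomer that gives the (2S) product), CH2Cl2, 0 °C to rt, slow addition of 9
Reagents that add atoms: none
Why: Rh2(PTTL)4, a chiral divalent rhodium carboxylate dimer, takes dinitrogen from 9 to give an electrophilic rhodium carbenoid at C3, which inserts into one benzylic C–H bond of an ortho 4-silyloxybenzyl ether through a concerted, asynchronous three-centre transition state with hydride-transfer character, forming C2–C3 and releasing the catalyst. The closest known reaction type is the chiral dirhodium carboxylate catalysed C–H insertion of 2-alkoxyaryl α-diazoketones to 2-substituted chroman-4-ones. Ring C closes by 1,6-insertion through a six-membered array (C3, C4, C4a, C8a, O1, C2), preferred here because the C–H bonds next to the ether oxygen are the only ones within reach and are activated by both that oxygen and the electron-rich aryl group. C2 is the only new stereocentre and is set under catalyst control: the phthalimido-tert-leucinate ligands differentiate the two enantiotopic hydrogens of the benzylic CH2, and insertion proceeds with retention at carbon. The two ether arms are exchanged by the twofold axis through the acyl-bearing and silyloxy-bearing ring carbons, so insertion into either arm gives the same enantiomer of 10. The selectivity that matters is C–H insertion over attack of the ether oxygen on the carbenoid (oxonium ylide formation, then [1,2]-benzyl shift); carboxylate ligands on rhodium, the low basicity of an aryl ether oxygen conjugated to the ortho acyl group, and the para-silyloxy donor, which helps hydride-type C–H cleavage more than radical-pair benzyl migration, all lean toward insertion. The prenyl alkenes are meta to the acyl carbon and cannot reach the carbenoid within the molecule, and slow addition keeps intermolecular cyclopropanation and carbene dimerisation down. The medium is neutral, so the new C2 centre is not exposed to base.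

Step 7
Reactants: 10 (2S)-5-[4-(tert-butyldimethylsilyloxy)benzyloxy]-7-(tert-butyldimethylsilyloxy)-2-[4-(tert-butyldimethylsilyloxy)phenyl]-6,8-bis(3-methylbut-2-en-1-yl)chroman-4-one
Product: 11 (2S)-7-(tert-butyldimethylsilyloxy)-2-[4-(tert-butyldimethylsilyloxy)phenyl]-5-hydroxy-6,8-bis(3-methylbut-2-en-1-yl)chroman-4-one
Conditions: MgBr2·OEt2 (3 equiv), toluene/Et2O, rt; aqueous work-up
Reagents that add atoms: none
Why: Chelation-controlled cleavage of an aryl benzyl ether ortho to a carbonyl: magnesium bridges O5 and the C4 carbonyl oxygen, and bromide displaces the electron-rich benzyl group at its primary carbon. The silyl ethers at O7 and O4' are not chelated and should stay. With no phenoxide at C4' and no Brønsted acid present, neither the C2–O1 bond nor the prenyl groups are put at risk.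

Step 8
Reactants: 11 (2S)-7-(tert-butyldimethylsilyloxy)-2-[4-(tert-butyldimethylsilyloxy)phenyl]-5-hydroxy-6,8-bis(3-methylbut-2-en-1-yl)chroman-4-one
Product: 12 (2S)-5,7-dihydroxy-2-(4-hydroxyphenyl)-6,8-bis(3-methylbut-2-en-1-yl)chroman-4-one (6,8-diprenylnaringenin)
Conditions: Bu4NF (3 equiv), AcOH (4 equiv), THF, 0 °C
Reagents that add atoms: none
Why: Fluoride desilylation of two aryl silyl ethers under acetic acid buffering. The buffer keeps the liberated 4'-phenol protonated, so neither quinone-methide opening of ring C nor retro-oxa-Michael opening should scramble C2, and the medium is too weakly acidic to cyclise the prenyl groups onto the neighbouring phenols.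

## Compound list

1 | 2,4,6-trihydroxyacetophenone | CC(=O)c1c(O)cc(O)cc1O | starting material
2 | prenyl bromide (1-bromo-3-methylbut-2-ene) | CC(C)=CCBr | starting material
3 | 1-[2,4,6-trihydroxy-3,5-bis(3-methylbut-2-en-1-yl)phenyl]ethanone | CC(=O)c1c(O)c(CC=C(C)C)c(O)c(CC=C(C)C)c1O | intermediate
4 | 1-[4-(tert-butyldimethylsilyloxy)-2,6-dihydroxy-3,5-bis(3-methylbut-2-en-1-yl)phenyl]ethanone | CC(=O)c1c(O)c(CC=C(C)C)c(O[Si](C)(C)C(C)(C)C)c(CC=C(C)C)c1O | intermediate
5 | 4-(tert-butyldimethylsilyloxy)benzaldehyde | O=Cc1ccc(O[Si](C)(C)C(C)(C)C)cc1 | starting material
6 | [4-(tert-butyldimethylsilyloxy)phenyl]methanol | OCc1ccc(O[Si](C)(C)C(C)(C)C)cc1 | intermediate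
7 | 1-{2,6-bis[4-(tert-butyldimethylsilyloxy)benzyloxy]-4-(tert-butyldimethylsilyloxy)-3,5-bis(3-methylbut-2-en-1-yl)phenyl}ethanone | CC(=O)c1c(OCc2ccc(O[Si](C)(C)C(C)(C)C)cc2)c(CC=C(C)C)c(O[Si](C)(C)C(C)(C)C)c(CC=C(C)C)c1OCc1ccc(O[Si](C)(C)C(C)(C)C)cc1 | intermediate
8 | 1-{2,6-bis[4-(tert-butyldimethylsilyloxy)benzyloxy]-4-(tert-butyldimethylsilyloxy)-3,5-bis(3-methylbut-2-en-1-yl)phenyl}-4,4,4-trifluorobutane-1,3-dione | O=C(CC(=O)C(F)(F)F)c1c(OCc2ccc(O[Si](C)(C)C(C)(C)C)cc2)c(CC=C(C)C)c(O[Si](C)(C)C(C)(C)C)c(CC=C(C)C)c1OCc1ccc(O[Si](C)(C)C(C)(C)C)cc1 | intermediate (not isolated)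
9 | 1-{2,6-bis[4-(tert-butyldimethylsilyloxy)benzyloxy]-4-(tert-butyldimethylsilyloxy)-3,5-bis(3-methylbut-2-en-1-yl)phenyl}-2-diazoethanone | [N-]=[N+]=CC(=O)c1c(OCc2ccc(O[Si](C)(C)C(C)(C)C)cc2)c(CC=C(C)C)c(O[Si](C)(C)C(C)(C)C)c(CC=C(C)C)c1OCc1ccc(O[Si](C)(C)C(C)(C)C)cc1 | intermediate
10 | (2S)-5-[4-(tert-butyldimethylsilyloxy)benzyloxy]-7-(tert-butyldimethylsilyloxy)-2-[4-(tert-butyldimethylsilyloxy)phenyl]-6,8-bis(3-methylbut-2-en-1-yl)chroman-4-one | CC(C)=CCc1c(O[Si](C)(C)C(C)(C)C)c(CC=C(C)C)c2c(c1OCc1ccc(O[Si](C)(C)C(C)(C)C)cc1)C(=O)C[C@@H](c1ccc(O[Si](C)(C)C(C)(C)C)cc1)O2 | intermediate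
11 | (2S)-7-(tert-butyldimethylsilyloxy)-2-[4-(tert-butyldimethylsilyloxy)phenyl]-5-hydroxy-6,8-bis(3-methylbut-2-en-1-yl)chroman-4-one | CC(C)=CCc1c(O[Si](C)(C)C(C)(C)C)c(CC=C(C)C)c2c(c1O)C(=O)C[C@@H](c1ccc(O[Si](C)(C)C(C)(C)C)cc1)O2 | intermediate
12 | (2S)-5,7-dihydroxy-2-(4-hydroxyphenyl)-6,8-bis(3-methylbut-2-en-1-yl)chroman-4-one (6,8-diprenylnaringenin) | CC(C)=CCc1c(O)c(CC=C(C)C)c2c(c1O)C(=O)C[C@@H](c1ccc(O)cc1)O2 | target

## Step count and weak points

Total: 8 steps. Longest linear sequence: 7 steps (1 to 3 to 4 to 7 to 9 to 10 to 11 to 12; step 3 is the side branch).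

**Step 6 (key step).** Two processes are most likely to fail. The first is diversion of the carbenoid to the ether oxygen, with ylide formation and migration of the electron-rich benzyl group. The second is weak discrimination between the enantiotopic benzylic hydrogens by an unsubstituted and therefore very reactive acceptor carbenoid. The fallback gives up the insertion and makes the C2–aryl bond instead. It sets out from 4 and returns at 11. Condensation of 4 with N,N-dimethylformamide dimethyl acetal should give the enaminone (E)-1-[4-(tert-butyldimethylsilyloxy)-2,6-dihydroxy-3,5-bis(3-methylbut-2-en-1-yl)phenyl]-3-(dimethylamino)prop-2-en-1-one F1. Mild acid closes it, with loss of dimethylamine, to 7-(tert-butyldimethylsilyloxy)-5-hydroxy-6,8-bis(3-methylbut-2-en-1-yl)-4H-chromen-4-one F2. Rhodium-catalysed asymmetric 1,4-addition of the purchased 4-(tert-butyldimethylsilyloxy)phenylboronic acid F3 ([Rh(OH)(cod)]2 with a chiral biaryl diphosphine, toluene/water) to F2 then gives 11 directly, and step 8 follows unchanged.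

**Step 7.** The concerns are Lewis-acid ionisation of the benzylic C2–O1 bond, which would erode the C2 configuration, and slow cleavage that invites closure of the C6 prenyl group onto the freed 5-hydroxyl. The fallback sets out from 10 and returns at 12. Buffered fluoride (Bu4NF/AcOH) removes all three silyl groups to give (2S)-7-hydroxy-5-(4-hydroxybenzyloxy)-2-(4-hydroxyphenyl)-6,8-bis(3-methylbut-2-en-1-yl)chroman-4-one F4. Brief exposure to a weakly basic aqueous phosphate buffer in acetonitrile then lets the 4-hydroxybenzyl ether leave by 1,6-elimination, with water capturing the quinone methide, to give 12. The pH and contact time must be kept as low as the elimination allows, because the same phenoxide-driven process can open ring C.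

**Step 4.** The second etherification has to take place at a chelated phenol flanked on both sides, so stalling at the mono-ether and alkylation of the reduced azodicarboxylate by the electron-rich benzylic phosphonium ion are the likely failures. The fallback sets out from 6 and returns at 7. Appel bromination of 6 (CBr4, PPh3) gives 4-(tert-butyldimethylsilyloxy)benzyl bromide F5, and Williamson alkylation of 4 with F5 (K2CO3, acetone, catalytic Bu4NI) gives 7. If carbonate removes the O4 silyl group, the conditions of step 2 would restore it.

**Step 1.** Statistical alkylation is the problem: under-alkylation, geminal dialkylation with loss of aromaticity and O-alkylation all compete, so throughput will be limited. The fallback sets out from 1 and returns at 3 without any new intermediate (F0). It is an acid-mediated Friedel–Crafts prenylation of 1 with 2-methylbut-3-en-2-ol and BF3·OEt2 in dioxane. This proceeds on the neutral phenol and cannot give the dearomatised gem-dialkyl product.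

## Further compounds

F1 | step 6 | (E)-1-[4-(tert-butyldimethylsilyloxy)-2,6-dihydroxy-3,5-bis(3-methylbut-2-en-1-yl)phenyl]-3-(dimethylamino)prop-2-en-1-one | CN(C)/C=C/C(=O)c1c(O)c(CC=C(C)C)c(O[Si](C)(C)C(C)(C)C)c(CC=C(C)C)c1O
F2 | step 6 | 7-(tert-butyldimethylsilyloxy)-5-hydroxy-6,8-bis(3-methylbut-2-en-1-yl)-4H-chromen-4-one | O=c1ccoc2c(CC=C(C)C)c(O[Si](C)(C)C(C)(C)C)c(CC=C(C)C)c(O)c12
F3 | step 6 | 4-(tert-butyldimethylsilyloxy)phenylboronic acid (purchased coupling partner) | OB(O)c1ccc(O[Si](C)(C)C(C)(C)C)cc1
F4 | step 7 | (2S)-7-hydroxy-5-(4-hydroxybenzyloxy)-2-(4-hydroxyphenyl)-6,8-bis(3-methylbut-2-en-1-yl)chroman-4-one | CC(C)=CCc1c(O)c(CC=C(C)C)c2c(c1OCc1ccc(O)cc1)C(=O)C[C@@H](c1ccc(O)cc1)O2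
F5 | step 4 | 4-(tert-butyldimethylsilyloxy)benzyl bromide | BrCc1ccc(O[Si](C)(C)C(C)(C)C)cc1
F0 | step 1 | none | none
A1 | alternative 1 | 2-(3-methylbut-2-en-1-yl)-3-(triisopropylsilyloxy)cyclobut-2-en-1-one | O=C1CC(O[Si](C(C)C)(C(C)C)C(C)C)=C1CC=C(C)C
A2 | alternative 1 | triisopropyl[(5-methylhex-4-en-1-yn-1-yl)oxy]silane | CC(C)=CCC#CO[Si](C(C)C)(C(C)C)C(C)C
A3 | alternative 1 | 2,4-bis(3-methylbut-2-en-1-yl)-3,5-bis(triisopropylsilyloxy)phenol | Oc1cc(O[Si](C(C)C)(C(C)C)C(C)C)c(CC=C(C)C)c(O[Si](C(C)C)(C(C)C)C(C)C)c1CC=C(C)C
A4 | alternative 2 | 1-methoxy-7-methyl-2-(3-methylbut-2-en-1-yl)-1,3-bis(trimethylsilyloxy)octa-1,3,6-triene | COC(O[Si](C)(C)C)=C(CC=C(C)C)C(O[Si](C)(C)C)=CCC=C(C)C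
A5 | alternative 2 | (2S)-5-bromo-2-[4-(tert-butyldimethylsilyloxy)phenyl]-2,3-dihydro-4H-pyran-4-one | O=C1C[C@@H](c2ccc(O[Si](C)(C)C(C)(C)C)cc2)OC=C1Br
A6 | alternative 2 | (2S)-2-[4-(tert-butyldimethylsilyloxy)phenyl]-5,7-dihydroxy-6,8-bis(3-methylbut-2-en-1-yl)chroman-4-one | CC(C)=CCc1c(O)c(CC=C(C)C)c2c(c1O)C(=O)C[C@@H](c1ccc(O[Si](C)(C)C(C)(C)C)cc1)O2
A7 | alternative 3 | 2,4-bis(tert-butyldimethylsilyloxy)-6-hydroxy-3,5-bis(3-methylbut-2-en-1-yl)benzaldehyde | O=Cc1c(O)c(CC=C(C)C)c(O[Si](C)(C)C(C)(C)C)c(CC=C(C)C)c1O[Si](C)(C)C(C)(C)C
A8 | alternative 3 | trimethyl orthoformate | COC(OC)OC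
A9 | alternative 3 | tert-butyl(dimethyl)(4-vinylphenoxy)silane | C=Cc1ccc(O[Si](C)(C)C(C)(C)C)cc1
A10 | alternative 3 | 3,5-bis(tert-butyldimethylsilyloxy)-6-(methoxymethylidene)-2,4-bis(3-methylbut-2-en-1-yl)cyclohexa-2,4-dien-1-one | COC=C1C(=O)C(CC=C(C)C)=C(O[Si](C)(C)C(C)(C)C)C(CC=C(C)C)=C1O[Si](C)(C)C(C)(C)C
A11 | alternative 3 | (2S,4S)-5,7-bis(tert-butyldimethylsilyloxy)-2-[4-(tert-butyldimethylsilyloxy)phenyl]-4-methoxy-6,8-bis(3-methylbut-2-en-1-yl)chromane (2,4-cis) | CO[C@H]1C[C@@H](c2ccc(O[Si](C)(C)C(C)(C)C)cc2)Oc2c(CC=C(C)C)c(O[Si](C)(C)C(C)(C)C)c(CC=C(C)C)c(O[Si](C)(C)C(C)(C)C)c21
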